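A small charge of L, the 32.0 mM of the green run, reads 8.3 mM of Z at 20 h and 8.1 mM at 38 h, the last reading being about a quarter of the charge.

| setting | teal | green | amber | grey |
|---|---|---|---|---|
| L | 80.0 mM | 32.0 mM | 240 mM | 80.0 mM |
| Z |  |  |  | 40.0 mM |
| time |  |  |  | 38 h |

| teal run: time / h | teal run: [Z] / mM | green run: time / h | green run: [Z] / mM | amber run: time / h | amber run: [Z] / mM |
|---|---|---|---|---|---|
| 1.5 | 2.6 | 1.5 | 0.2 | 1.5 | 11.9 |
| 2.9 | 6.0 | 2.9 | 2.4 | 2.9 | 23.6 |
| 5.5 | 12.1 | 5.5 | 2.7 | 5.5 | 41.5 |
| 10 | 17.7 | 10 | 5.1 | 10 | 63.5 |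
| 20 | 25.3 | 20 | 8.3 | 20 | 87.6 |
| 38 | 28.6 | 38 | 8.1 | 38 | 99.3 |

(scatter of a reading: 0.4 mM)

* reaction order in [L] at the outset, round the charge of the teal run, defined at two percent of the L turned into Z (one fixed amount of Z, the same in the runs compared)
* Z in the grey run at 38 h, as a share of the L charged

- Overall: L -> Z.
- Constant volume, constant temperature.
- An order is taken over about fifteen percent of the charge, up and down.
- A share of Z counts the Z that was charged too.

**What do you read first?** The tail of the teal run. Z forms at 0.760 mM h⁻¹ between 10 h and 20 h, then at 0.183 mM h⁻¹ up to 38 h. Setting each rate at the middle of its interval, I get the tail lifetime, the time in which the rate of Z formation falls by a factor of e: 9.85 h.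

**Does it belong to the teal run alone?** The amber run, read the same way, falls from 2.41 mM h⁻¹ to 0.650 mM h⁻¹, a lifetime of 10.7 h. Yet at 20 h its [Z] is 87.6 mM, higher than the teal run's 25.3 mM. The tail therefore looks like a clock, not a response to [Z].

**The grey run starts with 40.0 mM of Z. Isn't that the weak spot?** It is. The amber run stood at 41.5 mM at 5.5 h and still rose at 4.89 mM h⁻¹ up to 10 h, but its charge of L, 240 mM, was larger than the grey run's 80.0 mM. Still, I commit: the grey run has the teal run's charge of L and gains the teal run's 28.6 mM, which gives 85.7%.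

**And the order?** The rises from 2.9 h to 5.5 h in the amber and teal runs give me 0.980, a rough figure taken at equal time and not at equal Z.

The forecast, which differs from me on the order, gives 1.3 (1.08 to 1.55) and 85% (72% to 90%), holding that “Grey should then gain about what teal gained”.

The grey run gives 86.1%, a gain of 28.9 mM, and the order is 1.2. The fit in which the product binds the substrate had forecast 65.6% for the grey run.

    2 L ⇌ E + L (14.11 M⁻¹ h⁻¹, 1.555 M⁻¹ h⁻¹)
    E → Z (0.09756 h⁻¹)
    L → Xi (0.2470 h⁻¹)
    2 L → Lx (6.192 M⁻¹ h⁻¹)

Counted in the tail lifetime, the amber run reached a quarter of its charge as Z at 9.24 h, or 0.938 lifetimes, and the green run at 21.2 h, or 2.15 lifetimes.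

Readings and results come from a simulation for substances that don't exist, and the scatter is random.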